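**Strategy.** The plan cuts the two bonds C9–C10 (ring B) and C4–C5 (ring A), so that the whole trans-decalin unravels to an open-chain β-keto ester. It exploits three features: the quaternary C9, which can sit between a C8 ketone and an ester standing in for the C9 methyl; the fully substituted C5 opposite H-10; and the C4=C11 methylene. One oxidative radical cascade closes both rings, sets C9, C10 and C5, and ends as the exocyclic alkene. The precursor is the 8-phenylmenthyl ester of (6E)-6-methyl-3-oxo-2-(2,3,5,6-tetramethoxybenzyl)dodeca-6,11-dienoic acid; the auxiliary enantiomer is chosen to deliver the target's configuration by facial shielding.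

Key step: step 10

Numbering used: decalin atoms are C1–C10, with C4 carrying the C11 methylene, C5 the angular methyl, C8 and C9 the vicinal methyl groups and C10 the ring-fusion hydrogen; the target is (5R,8R,9S,10R), all three methyl groups cis, trans-fused.

Assumption: in the free C9 radical the ester carbonyl lies syn to C8 and the ketone oxygen anti to the ester; on that model an 8-phenylmenthyl ester would leave open only one face, so the alcohol, which is commercially available, is used in the handedness that leads to the (1S,4aR,8aS) decalin 18.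

**Route**

Step 1
Reactants: 1 hex-5-en-1-ol
Product: 2 hex-5-enal
Conditions: TEMPO (10 mol%), PhI(OAc)2 (1.1 equiv), CH2Cl2, rt
Reagents that add atoms: none
Why: TEMPO-catalysed oxidation of a primary alcohol with PhI(OAc)2 as terminal oxidant should stop at the aldehyde and leave the terminal alkene untouched; the volatile aldehyde is carried on as its CH2Cl2 solution.

Step 2
Reactants: 2 hex-5-enal; 3 ethyl 2-(triphenyl-λ5-phosphanylidene)propanoate
Product: 4 ethyl (2E)-2-methylocta-2,7-dienoate
Conditions: CH2Cl2, rt → 40 °C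
Reagents that add atoms: none
Why: Wittig olefination with a stabilised α-methyl ylide should give the (E)-trisubstituted enoate (chain trans to the ester), the geometry that later becomes the (E)-C5=C10 alkene.

Step 3
Reactants: 4 ethyl (2E)-2-methylocta-2,7-dienoate
Product: 5 (2E)-2-methylocta-2,7-dien-1-ol
Conditions: i-Bu2AlH (2.2 equiv), CH2Cl2, −78 → 0 °C; aq. potassium sodium tartrate
Reagents that add atoms: none
Why: 1,2-reduction of the conjugated ester with i-Bu2AlH should give the allylic alcohol with both alkenes and the (E) geometry intact.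

Step 4
Reactants: 5 (2E)-2-methylocta-2,7-dien-1-ol
Product: 6 (6E)-8-bromo-7-methylocta-1,6-diene
Conditions: PBr3 (0.4 equiv), Et2O, 0 °C
Reagents that add atoms: phosphorus tribromide, BrP(Br)Br
Why: bromination of a primary allylic alcohol with PBr3 runs by SN2 displacement of the phosphite at 0 °C, so the (E)-alkene should be kept with little allylic transposition.

Step 5
Reactants: 7 8-phenylmenthol; 8 2,2,6-trimethyl-4H-1,3-dioxin-4-one
Product: 10 8-phenylmenthyl 3-oxobutanoate, via acetylketene 9 (not isolated)
Conditions: xylene, 140 °C, acetone distilled off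
Reagents that add atoms: none
Why: acetoacetylation by acetylketene, released from the dioxinone by thermal retro-[4+2] cycloaddition, acylates even this hindered secondary alcohol without base, and the carbinol configuration is not touched.

Step 6
Reactants: 10 8-phenylmenthyl 3-oxobutanoate; 6 (6E)-8-bromo-7-methylocta-1,6-diene
Product: 12 8-phenylmenthyl (6E)-6-methyl-3-oxododeca-6,11-dienoate, via dianion 11 (not isolated)
Conditions: NaH (1.1 equiv), THF, 0 °C; n-BuLi (1.05 equiv), 0 °C; 6, 0 °C → rt; aq. NH4Cl
Reagents that add atoms: none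
Why: acetoacetate dianion alkylation: the more nucleophilic terminal carbanion displaces the allylic bromide by SN2, so chain extension should occur only at the methyl carbon, with the (E)-alkene carried over.

Step 7
Reactants: 13 1,2,4,5-tetramethoxybenzene
Product: 15 (2,3,5,6-tetramethoxyphenyl)methanol, via aryllithium 14 (not isolated)
Conditions: n-BuLi (1.1 equiv), TMEDA, THF, 0 °C → rt; (CH2O)n, 0 °C → rt; H2O
Reagents that add atoms: paraformaldehyde (as formaldehyde), C=O
Why: directed ortho-lithiation between two methoxy groups (the two free ring positions are equivalent) followed by hydroxymethylation of the aryllithium with formaldehyde should give the benzylic alcohol in one operation.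

Step 8
Reactants: 15 (2,3,5,6-tetramethoxyphenyl)methanol
Product: 16 3-(bromomethyl)-1,2,4,5-tetramethoxybenzene
Conditions: PBr3 (0.4 equiv), Et2O, 0 °C
Reagents that add atoms: phosphorus tribromide, BrP(Br)Br
Why: substitution of the benzylic alcohol by bromide with PBr3; the electron-rich, reactive bromide is used without storage.

Step 9
Reactants: 12 8-phenylmenthyl (6E)-6-methyl-3-oxododeca-6,11-dienoate; 16 3-(bromomethyl)-1,2,4,5-tetramethoxybenzene
Product: 17 8-phenylmenthyl (6E)-6-methyl-3-oxo-2-[(2,3,5,6-tetramethoxyphenyl)methyl]dodeca-6,11-dienoate (both C2 epimers)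
Conditions: K2CO3 (1.5 equiv), acetone, reflux
Reagents that add atoms: none
Why: C-alkylation of the β-keto ester at the doubly activated C2 with a benzylic bromide; the two ortho-methoxy groups and the bulky ester should suppress a second alkylation, and the new C2 centre forms as both epimers, which does not matter because it becomes the planar C9 radical.

Step 10
Reactants: 17 8-phenylmenthyl (6E)-6-methyl-3-oxo-2-[(2,3,5,6-tetramethoxyphenyl)methyl]dodeca-6,11-dienoate
Product: 18 8-phenylmenthyl (1S,4aR,8aS)-4a-methyl-5-methylidene-2-oxo-1-[(2,3,5,6-tetramethoxyphenyl)methyl]decahydronaphthalene-1-carboxylate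
Conditions: Mn(OAc)3·2H2O (2.2 equiv), Cu(OAc)2·H2O (0.2 equiv), degassed AcOH (0.05 M), rt
Reagents that add atoms: none
Why: Slow enolisation gives a trivalent-manganese enolate that loses Mn(OAc)2 to leave the free, electrophilic C9 radical between the C8 ketone and the ester; this is the Mn(OAc)3/Cu(OAc)2 oxidative free-radical polycyclisation of α-substituted unsaturated β-keto esters, known also for 8-phenylmenthyl esters. Ring B closes 6-endo-trig (C9 onto C10), preferred over 5-exo because the methyl on C5 hinders that terminus and makes the resulting C5 radical tertiary; ring A closes 6-exo-trig (C5 onto C4), and the primary C11 radical is captured by divalent copper, whose alkylcopper intermediate can lose only H-4, so the C4=C11 methylene forms directly and copper is reoxidised by manganese. C10 is set in the chair transition state of the first closure, where the (E)-alkene places the C1 chain equatorial and H-10 anti to the ester; C5 is set in the second chair closure, where the new C4–C5 bond is equatorial on ring B and the methyl ends axial, anti to H-10 (trans fusion). At C9 the dipole-minimised radical keeps the ketone oxygen anti to the ester, so the ester becomes axial and syn to the C5 methyl while the arylmethyl group is equatorial, and the phenyl ring of the auxiliary (the enantiomer that furnishes 18) stacks over one face so that C10 bonds to the other, which fixes the absolute sense. Ring closure must outrun oxidation of the tertiary C5 radical and of the arene: catalytic copper, room temperature, no chelating Lewis acid and the two ortho-methoxy groups (no aryl trapping) serve this, and the product has no α-hydrogen at C9, so it is not oxidised further.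

Step 11
Reactants: 18 8-phenylmenthyl (1S,4aR,8aS)-4a-methyl-5-methylidene-2-oxo-1-[(2,3,5,6-tetramethoxyphenyl)methyl]decahydronaphthalene-1-carboxylate
Product: 20 8-phenylmenthyl (1S,2R,4aR,8aS)-2-[(methoxyoxalyl)oxy]-2,4a-dimethyl-5-methylidene-1-[(2,3,5,6-tetramethoxyphenyl)methyl]decahydronaphthalene-1-carboxylate, via dichlorocerium alkoxide 19 (not isolated)
Conditions: MeLi (1.5 equiv), CeCl3 (1.5 equiv, dried), THF, −78 °C; ClC(O)CO2Me (2 equiv), −78 → 0 °C
Reagents that add atoms: methyllithium, [Li]C; methyl chlorooxoacetate, COC(=O)C(=O)Cl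
Why: organocerium 1,2-addition: the weakly basic methylcerium reagent should add to the hindered, enolisable C8 ketone and not to the neopentyl ester, from the face of H-10 opposite the axial ester, and O-acylation of the alkoxide at low temperature forestalls retro-aldol cleavage of C8–C9; the C8 configuration made here is erased in step 12.

Step 12
Reactants: 20 8-phenylmenthyl (1S,2R,4aR,8aS)-2-[(methoxyoxalyl)oxy]-2,4a-dimethyl-5-methylidene-1-[(2,3,5,6-tetramethoxyphenyl)methyl]decahydronaphthalene-1-carboxylate
Product: 21 8-phenylmenthyl (1R,2R,4aR,8aS)-2,4a-dimethyl-5-methylidene-1-[(2,3,5,6-tetramethoxyphenyl)methyl]decahydronaphthalene-1-carboxylate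
Conditions: Bu3SnH (2 equiv), AIBN (0.2 equiv), toluene, 110 °C
Reagents that add atoms: none
Why: radical deoxygenation of a tertiary methyl oxalate with Bu3SnH: stannyl radical addition and C8–O scission give the planar tertiary C8 radical, which should take hydrogen axially on the face of H-10, anti to the axial C9 ester, so that the C8 methyl ends equatorial and cis to the C5 methyl (8R); the 1,1-disubstituted alkene does not enter the chain.

Step 13
Reactants: 21 8-phenylmenthyl (1R,2R,4aR,8aS)-2,4a-dimethyl-5-methylidene-1-[(2,3,5,6-tetramethoxyphenyl)methyl]decahydronaphthalene-1-carboxylate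
Product: 22 {(1R,2R,4aR,8aS)-2,4a-dimethyl-5-methylidene-1-[(2,3,5,6-tetramethoxyphenyl)methyl]decahydronaphthalen-1-yl}methanol
Conditions: LiAlH4 (4 equiv), THF, reflux; H2O, aq. NaOH
Reagents that add atoms: none
Why: LiAlH4 reduction cleaves the hindered neopentyl ester, which would resist saponification, to the primary alcohol and returns the auxiliary 7 for reuse.

Step 14
Reactants: 22 {(1R,2R,4aR,8aS)-2,4a-dimethyl-5-methylidene-1-[(2,3,5,6-tetramethoxyphenyl)methyl]decahydronaphthalen-1-yl}methanol
Product: 23 (1R,2R,4aR,8aS)-2,4a-dimethyl-5-methylidene-1-[(2,3,5,6-tetramethoxyphenyl)methyl]decahydronaphthalene-1-carbaldehyde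
Conditions: Dess–Martin periodinane (1.5 equiv), CH2Cl2, rt
Reagents that add atoms: none
Why: Dess–Martin oxidation of the neopentyl alcohol should give the aldehyde, which has no α-hydrogen and therefore cannot epimerise or enolise.

Step 15
Reactants: 23 (1R,2R,4aR,8aS)-2,4a-dimethyl-5-methylidene-1-[(2,3,5,6-tetramethoxyphenyl)methyl]decahydronaphthalene-1-carbaldehyde
Product: 25 1,2,4,5-tetramethoxy-3-{[(1S,2R,4aR,8aR)-1,2,4a-trimethyl-5-methylidenedecahydronaphthalen-1-yl]methyl}benzene, via hydrazone 24 (not isolated)
Conditions: N2H4·H2O (10 equiv), KOH (5 equiv), diethylene glycol, 130 °C then 200 °C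
Reagents that add atoms: none
Why: Wolff–Kishner reduction under Huang-Minlon conditions converts the hindered aldehyde through its hydrazone into the C9 methyl group with loss of N2; no stereocentre is involved, and the isolated alkene and the aryl ethers should survive the base.

Step 16
Reactants: 25 1,2,4,5-tetramethoxy-3-{[(1S,2R,4aR,8aR)-1,2,4a-trimethyl-5-methylidenedecahydronaphthalen-1-yl]methyl}benzene
Product: 26 2,5-dimethoxy-3-{[(1S,2R,4aR,8aR)-1,2,4a-trimethyl-5-methylidenedecahydronaphthalen-1-yl]methyl}cyclohexa-2,5-diene-1,4-dione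
Conditions: (NH4)2Ce(NO3)6 (2.5 equiv), MeCN/H2O, 0 °C
Reagents that add atoms: water, O
Why: oxidative demethylation of the para-dimethoxyarene by tetravalent cerium in aqueous MeCN should give the 2,5-dimethoxy-1,4-quinone (either para pair of methoxy groups leads to the same quinone) without touching the isolated alkene.

Step 17
Reactants: 26 2,5-dimethoxy-3-{[(1S,2R,4aR,8aR)-1,2,4a-trimethyl-5-methylidenedecahydronaphthalen-1-yl]methyl}cyclohexa-2,5-diene-1,4-dione
Product: 27 2-hydroxy-5-methoxy-3-{[(1S,2R,4aR,8aR)-1,2,4a-trimethyl-5-methylidenedecahydronaphthalen-1-yl]methyl}cyclohexa-2,5-diene-1,4-dione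
Conditions: KOH (2 M aq.), MeOH, rt; then aq. HCl
Reagents that add atoms: potassium hydroxide, [K+].[OH-]
Why: addition–elimination of hydroxide on a vinylogous ester: the methoxy group next to the alkyl-bearing carbon is twisted out of conjugation and should be replaced first, and the hydroxyquinone anion formed is inert to a second exchange, so acidification gives the target.

**Compound list**

1 | hex-5-en-1-ol | C=CCCCCO | starting material
2 | hex-5-enal | C=CCCCC=O | intermediate
3 | ethyl 2-(triphenyl-λ5-phosphanylidene)propanoate | CCOC(=O)C(C)=P(c1ccccc1)(c1ccccc1)c1ccccc1 | starting material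
4 | ethyl (2E)-2-methylocta-2,7-dienoate | C=CCCC/C=C(\C)C(=O)OCC | intermediate
5 | (2E)-2-methylocta-2,7-dien-1-ol | C=CCCC/C=C(\C)CO | intermediate
6 | (6E)-8-bromo-7-methylocta-1,6-diene | C=CCCC/C=C(\C)CBr | intermediate
7 | 8-phenylmenthol, 5-methyl-2-(2-phenylpropan-2-yl)cyclohexan-1-ol (one enantiomer; auxiliary stereocentres left unspecified in the SMILES of 7 and of all its esters) | CC1CCC(C(C1)O)C(C)(C)c1ccccc1 | starting material
8 | 2,2,6-trimethyl-4H-1,3-dioxin-4-one | CC1=CC(=O)OC(C)(C)O1 | starting material
9 | acetylketene | CC(=O)C=C=O | intermediate (not isolated)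
10 | 8-phenylmenthyl 3-oxobutanoate | CC(=O)CC(=O)OC1CC(C)CCC1C(C)(C)c1ccccc1 | intermediate
11 | sodium lithium dienolate (dianion) of 10 | [Na+].[Li+].C=C([O-])C=C([O-])OC1CC(C)CCC1C(C)(C)c1ccccc1 | intermediate (not isolated)
12 | 8-phenylmenthyl (6E)-6-methyl-3-oxododeca-6,11-dienoate | C=CCCC/C=C(\C)CCC(=O)CC(=O)OC1CC(C)CCC1C(C)(C)c1ccccc1 | intermediate
13 | 1,2,4,5-tetramethoxybenzene | COc1cc(OC)c(OC)cc1OC | starting material
14 | (2,3,5,6-tetramethoxyphenyl)lithium | [Li]c1c(OC)c(OC)cc(OC)c1OC | intermediate (not isolated)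
15 | (2,3,5,6-tetramethoxyphenyl)methanol | OCc1c(OC)c(OC)cc(OC)c1OC | intermediate
16 | 3-(bromomethyl)-1,2,4,5-tetramethoxybenzene | BrCc1c(OC)c(OC)cc(OC)c1OC | intermediate
17 | 8-phenylmenthyl (6E)-6-methyl-3-oxo-2-[(2,3,5,6-tetramethoxyphenyl)methyl]dodeca-6,11-dienoate, both C2 epimers | C=CCCC/C=C(\C)CCC(=O)C(Cc1c(OC)c(OC)cc(OC)c1OC)C(=O)OC1CC(C)CCC1C(C)(C)c1ccccc1 | intermediate
18 | 8-phenylmenthyl (1S,4aR,8aS)-4a-methyl-5-methylidene-2-oxo-1-[(2,3,5,6-tetramethoxyphenyl)methyl]decahydronaphthalene-1-carboxylate (ester axial and cis to the C5 methyl, trans-fused) | C=C1CCC[C@@H]2[C@@](C(=O)OC3CC(C)CCC3C(C)(C)c3ccccc3)(Cc3c(OC)c(OC)cc(OC)c3OC)C(=O)CC[C@@]12C | intermediate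
19 | dichlorocerium C8 alkoxide of the methyl adduct of 18 (C8 methyl on the face of H-10) | C=C1CCC[C@@H]2[C@@](C(=O)OC3CC(C)CCC3C(C)(C)c3ccccc3)(Cc3c(OC)c(OC)cc(OC)c3OC)[C@](C)(O[Ce](Cl)Cl)CC[C@@]12C | intermediate (not isolated)
20 | 8-phenylmenthyl (1S,2R,4aR,8aS)-2-[(methoxyoxalyl)oxy]-2,4a-dimethyl-5-methylidene-1-[(2,3,5,6-tetramethoxyphenyl)methyl]decahydronaphthalene-1-carboxylate | C=C1CCC[C@@H]2[C@@](C(=O)OC3CC(C)CCC3C(C)(C)c3ccccc3)(Cc3c(OC)c(OC)cc(OC)c3OC)[C@](C)(OC(=O)C(=O)OC)CC[C@@]12C | intermediate
21 | 8-phenylmenthyl (1R,2R,4aR,8aS)-2,4a-dimethyl-5-methylidene-1-[(2,3,5,6-tetramethoxyphenyl)methyl]decahydronaphthalene-1-carboxylate | C=C1CCC[C@@H]2[C@@](C(=O)OC3CC(C)CCC3C(C)(C)c3ccccc3)(Cc3c(OC)c(OC)cc(OC)c3OC)[C@H](C)CC[C@@]12C | intermediate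
22 | {(1R,2R,4aR,8aS)-2,4a-dimethyl-5-methylidene-1-[(2,3,5,6-tetramethoxyphenyl)methyl]decahydronaphthalen-1-yl}methanol | C=C1CCC[C@@H]2[C@@](CO)(Cc3c(OC)c(OC)cc(OC)c3OC)[C@H](C)CC[C@@]12C | intermediate
23 | (1R,2R,4aR,8aS)-2,4a-dimethyl-5-methylidene-1-[(2,3,5,6-tetramethoxyphenyl)methyl]decahydronaphthalene-1-carbaldehyde | C=C1CCC[C@@H]2[C@@](C=O)(Cc3c(OC)c(OC)cc(OC)c3OC)[C@H](C)CC[C@@]12C | intermediate
24 | (E)-hydrazone of aldehyde 23 | C=C1CCC[C@@H]2[C@@](/C=N/N)(Cc3c(OC)c(OC)cc(OC)c3OC)[C@H](C)CC[C@@]12C | intermediate (not isolated)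
25 | 1,2,4,5-tetramethoxy-3-{[(1S,2R,4aR,8aR)-1,2,4a-trimethyl-5-methylidenedecahydronaphthalen-1-yl]methyl}benzene | C=C1CCC[C@@H]2[C@@](C)(Cc3c(OC)c(OC)cc(OC)c3OC)[C@H](C)CC[C@@]12C | intermediate
26 | 2,5-dimethoxy-3-{[(1S,2R,4aR,8aR)-1,2,4a-trimethyl-5-methylidenedecahydronaphthalen-1-yl]methyl}cyclohexa-2,5-diene-1,4-dione | C=C1CCC[C@@H]2[C@@](C)(CC3=C(OC)C(=O)C=C(OC)C3=O)[C@H](C)CC[C@@]12C | intermediate
27 | 2-hydroxy-5-methoxy-3-{[(1S,2R,4aR,8aR)-1,2,4a-trimethyl-5-methylidenedecahydronaphthalen-1-yl]methyl}cyclohexa-2,5-diene-1,4-dione | C=C1CCC[C@@H]2[C@@](C)(CC3=C(O)C(=O)C=C(OC)C3=O)[C@H](C)CC[C@@]12C | target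

**Step count and risk**

Total step count: 17. Longest linear sequence: 14 steps (steps 1–4, 6, 9–17).

Steps most likely to fail:

1. Step 10. The tertiary C5 radical, or the electron-rich arene, may be oxidised by the metal oxidants before the slower 6-exo closure of ring A, which would stop the cascade after one ring. The fallback sets out from 17 and rejoins the route at 18. Deprotonation and iodination of 17 (NaH, then N-iodosuccinimide, THF, 0 °C) should give the α-iodo β-keto ester F1. Irradiation with (Bu3Sn)2 (0.1 equiv, sunlamp, benzene, 80 °C) starts an iodine atom transfer radical bicyclisation: the same C9 radical closes the same two rings in a chain that contains no oxidant, and the C11 radical takes iodine from F1 to give the primary iodide F2. Dehydroiodination (DBU, toluene, 90 °C), for which only H-4 is available, then gives 18.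

2. Step 11. The hindered C8 ketone may enolise instead of adding the methyl group, or the adduct may revert by retro-aldol cleavage before it is acylated; the hydrogen transfer of step 12 could also show poor facial selectivity. The fallback sets out from 18, bypasses steps 11 and 12 and rejoins at 21. Buffered mCPBA (NaHCO3, CH2Cl2, 0 °C) masks the C4=C11 alkene as the spiro-epoxide F3. Wittig methylenation of the C8 ketone (Ph3P=CH2, toluene, 80 °C) gives the methylene epoxide F4. Hydrogenation (H2, Pd/C, EtOAc) should deliver hydrogen to the C8 methylene from the face of H-10, anti to the axial ester, and give the 8-methyl epoxide F5 with the equatorial methyl. Deoxygenation of the epoxide with WCl6/n-BuLi (THF, 0 °C → rt) restores the C4 methylene and gives 21.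

3. Step 15. The crowded hydrazone may be reduced incompletely, or aryl methyl ethers may be cleaved by hydroxide at 200 °C. The fallback sets out from 22, bypasses 23 and 24 and rejoins at 25. Xanthate formation (NaH, CS2, then MeI, THF) gives the S-methyl xanthate F6, and Barton–McCombie deoxygenation (Bu3SnH, AIBN, xylene, 140 °C) of this primary xanthate should give 25.

Further compounds
F1 | step 10 | 8-phenylmenthyl (6E)-2-iodo-6-methyl-3-oxo-2-[(2,3,5,6-tetramethoxyphenyl)methyl]dodeca-6,11-dienoate, both C2 epimers | C=CCCC/C=C(\C)CCC(=O)C(I)(Cc1c(OC)c(OC)cc(OC)c1OC)C(=O)OC1CC(C)CCC1C(C)(C)c1ccccc1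
F2 | step 10 | C11 primary iodide of the bicyclic keto ester (iodomethyl at C4 equatorial, otherwise as 18) | IC[C@@H]1CCC[C@@H]2[C@@](C(=O)OC3CC(C)CCC3C(C)(C)c3ccccc3)(Cc3c(OC)c(OC)cc(OC)c3OC)C(=O)CC[C@@]12C
F3 | step 11 | C4/C11 spiro-epoxide of 18, either C4 epimer | O1CC12CCC[C@@H]3[C@@](C(=O)OC4CC(C)CCC4C(C)(C)c4ccccc4)(Cc4c(OC)c(OC)cc(OC)c4OC)C(=O)CC[C@@]23C
F4 | step 11 | C8-methylidene analogue of F3 | O1CC12CCC[C@@H]3[C@@](C(=O)OC4CC(C)CCC4C(C)(C)c4ccccc4)(Cc4c(OC)c(OC)cc(OC)c4OC)C(=C)CC[C@@]23C
F5 | step 11 | C4/C11 spiro-epoxide of 21 (8R, equatorial C8 methyl) | O1CC12CCC[C@@H]3[C@@](C(=O)OC4CC(C)CCC4C(C)(C)c4ccccc4)(Cc4c(OC)c(OC)cc(OC)c4OC)[C@H](C)CC[C@@]23C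
F6 | step 15 | O-alkyl S-methyl dithiocarbonate (xanthate) of alcohol 22 | C=C1CCC[C@@H]2[C@@](COC(=S)SC)(Cc3c(OC)c(OC)cc(OC)c3OC)[C@H](C)CC[C@@]12C
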